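**Strategy.** Everything rests on disconnecting the C2–C3 bond of ring C and closing that ring by intramolecular carbene C–H insertion. The feature exploited is C2 itself: it is benzylic (ring B) and bound to the ring oxygen O1. In the open form it is simply the CH2 of an O-benzyl ether, whose two enantiotopic hydrogens are the most hydridic C–H bonds in the molecule and lie six atoms from the future C3. The precursor is therefore a fully substituted ring A aryl diazomethyl ketone carrying an ortho benzyloxy group. A chiral dirhodium carboxylate should form C2–C3, ring C and the (2S) centre in one operation.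

Key step: step 5

The enantiomer of Rh2(PTTL)4 in step 5 is chosen to favour the (2S) product.

In the names below, "geranyl" means (2E)-3,7-dimethylocta-2,6-dien-1-yl.

**Step 1**
Reactants: 1 2',6'-dihydroxy-4'-methoxyacetophenone; 2 geranyl bromide
Product: 3 3'-geranyl-2',6'-dihydroxy-4'-methoxyacetophenone
Conditions: 2 (0.9 equiv), 10% aq KOH, 0 °C to rt; unreacted 1 recovered
Reagents that add atoms: none
Why: Nuclear C-alkylation of an acylphloroglucinol-type phenoxide by SN2 at the primary allylic bromide (no allylic transposition, so the E alkene is kept); the two nucleophilic ring carbons are equivalent by symmetry, water disfavours O-alkylation and a deficit of 2 limits double alkylation.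

**Step 2**
Reactants: 3 3'-geranyl-2',6'-dihydroxy-4'-methoxyacetophenone
Product: 4 3'-geranyl-2'-hydroxy-4'-methoxy-6'-(triisopropylsilyloxy)acetophenone
Conditions: TIPSCl (1.1 equiv), imidazole, CH2Cl2, 0 °C to rt
Reagents that add atoms: triisopropylsilyl chloride (TIPSCl), CC(C)[Si](Cl)(C(C)C)C(C)C
Why: Sterically controlled phenol silylation: the 6'-OH has only the acetyl group as ortho neighbour whereas the 2'-OH is flanked by acetyl and the geranyl CH2, so the bulky silyl chloride should take the 6'-oxygen, and the remaining OH is then locked in the hydrogen bond to the carbonyl so that bis-silylation should not follow.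

**Step 3**
Reactants: 4 3'-geranyl-2'-hydroxy-4'-methoxy-6'-(triisopropylsilyloxy)acetophenone; 5 benzyl bromide
Product: 6 2'-benzyloxy-3'-geranyl-4'-methoxy-6'-(triisopropylsilyloxy)acetophenone
Conditions: 5, anhydrous K2CO3, Bu4NI (cat.), acetone, reflux
Reagents that add atoms: none
Why: Williamson etherification of the chelated, di-ortho-substituted phenol, helped by heating and iodide catalysis; the aryl TIPS ether and the alkenes should tolerate anhydrous carbonate.

**Step 4**
Reactants: 6 2'-benzyloxy-3'-geranyl-4'-methoxy-6'-(triisopropylsilyloxy)acetophenone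
Product: 8 1-[2-(benzyloxy)-3-geranyl-4-methoxy-6-(triisopropylsilyloxy)phenyl]-2-diazoethanone, via trifluoroacetyl ketone 7 (not isolated)
Conditions: LiN(SiMe3)2, THF, −78 °C, then CF3CO2CH2CF3; crude 7, then MsN3, Et3N, H2O, MeCN, rt
Reagents that add atoms: 2,2,2-trifluoroethyl trifluoroacetate, O=C(OCC(F)(F)F)C(F)(F)F (its trifluoroacetyl group is carried only by 7); methanesulfonyl azide, CS(=O)(=O)N=[N+]=[N-]
Why: Detrifluoroacetylative diazo transfer: the kinetic lithium enolate of the methyl ketone is trifluoroacetylated to the 1,3-diketone 7, which is acidic enough for Regitz-type diazo transfer from MsN3, the trifluoroacetyl group leaving on the sulfonamide nitrogen to give the terminal α-diazoketone.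

**Step 5**
Reactants: 8 1-[2-(benzyloxy)-3-geranyl-4-methoxy-6-(triisopropylsilyloxy)phenyl]-2-diazoethanone
Product: 9 (2S)-8-geranyl-7-methoxy-2-phenyl-5-(triisopropylsilyloxy)chroman-4-one
Conditions: Rh2(PTTL)4 (dirhodium tetrakis[N-phthaloyl-tert-leucinate], 2 mol%; enantiomer that gives the required C2 configuration), toluene, 0 °C, slow addition of 8
Reagents that add atoms: none
Why: Rh2(PTTL)4, a carboxylate of divalent rhodium, should expel N2 from 8 to give an electrophilic rhodium carbene at the future C3, which inserts through a concerted, hydride-transfer-like three-centre transition state into one C–H bond of the OCH2Ph group and so forms the C2–C3 bond. The closest known reaction type is the intramolecular rhodium carbene C–H insertion of ortho-alkoxyaryl α-diazoketones to chroman-4-ones, together with the insertion of aryl diazoacetates into benzyl aryl ether C–H bonds under the same phthaloyl-tert-leucinate catalysts. Ring C is the only ring closed, as a six-membered ring by 1,6-insertion (carbene carbon, C4, C4a, C8a, O1, C2). The C2 stereocentre arises from the choice between the two enantiotopic benzylic hydrogens, which is controlled by the chiral carboxylate pocket of the catalyst, the insertion itself proceeding with retention at carbon. The step needs C–H insertion to win over oxonium ylide formation with 1,2-benzyl shift, over attack on the second ortho oxygen and over cyclopropanation: the benzylic C–H α to oxygen is the most activated C–H bond, the other ortho oxygen carries silicon and has neither an α-C–H bond nor a migrating group, and the geranyl chain is attached meta to the carbene-bearing carbon so that cyclopropanation would need a strained meta-bridged ring. Slow addition at low concentration should suppress carbene dimerisation.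

**Step 6**
Reactants: 9 (2S)-8-geranyl-7-methoxy-2-phenyl-5-(triisopropylsilyloxy)chroman-4-one
Product: 10 (2S)-8-geranyl-5-hydroxy-7-methoxy-2-phenylchroman-4-one (target)
Conditions: Bu4NF, AcOH (1:1), THF, 0 °C
Reagents that add atoms: none
Why: Fluoride-mediated cleavage of the aryl silyl ether (Si–F bond formation); the acetic acid buffer keeps the medium non-basic, so the 5-hydroxyflavanone should not open to the chalcone by retro-oxa-Michael reaction and the C2 configuration should be retained.

**Compound list**

1 | 2',6'-dihydroxy-4'-methoxyacetophenone | CC(=O)c1c(O)cc(OC)cc1O | starting material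
2 | geranyl bromide, (2E)-1-bromo-3,7-dimethylocta-2,6-diene | CC(C)=CCC/C(C)=C/CBr | starting material
3 | 3'-geranyl-2',6'-dihydroxy-4'-methoxyacetophenone | CC(=O)c1c(O)cc(OC)c(C/C=C(\C)CCC=C(C)C)c1O | intermediate
4 | 3'-geranyl-2'-hydroxy-4'-methoxy-6'-(triisopropylsilyloxy)acetophenone | CC(=O)c1c(O[Si](C(C)C)(C(C)C)C(C)C)cc(OC)c(C/C=C(\C)CCC=C(C)C)c1O | intermediate
5 | benzyl bromide | BrCc1ccccc1 | starting material
6 | 2'-benzyloxy-3'-geranyl-4'-methoxy-6'-(triisopropylsilyloxy)acetophenone | CC(=O)c1c(O[Si](C(C)C)(C(C)C)C(C)C)cc(OC)c(C/C=C(\C)CCC=C(C)C)c1OCc1ccccc1 | intermediate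
7 | 1-[2-(benzyloxy)-3-geranyl-4-methoxy-6-(triisopropylsilyloxy)phenyl]-4,4,4-trifluorobutane-1,3-dione (not isolated) | O=C(CC(=O)C(F)(F)F)c1c(O[Si](C(C)C)(C(C)C)C(C)C)cc(OC)c(C/C=C(\C)CCC=C(C)C)c1OCc1ccccc1 | intermediate
8 | 1-[2-(benzyloxy)-3-geranyl-4-methoxy-6-(triisopropylsilyloxy)phenyl]-2-diazoethanone | [N-]=[N+]=CC(=O)c1c(O[Si](C(C)C)(C(C)C)C(C)C)cc(OC)c(C/C=C(\C)CCC=C(C)C)c1OCc1ccccc1 | intermediate
9 | (2S)-8-geranyl-7-methoxy-2-phenyl-5-(triisopropylsilyloxy)chroman-4-one | COc1cc(O[Si](C(C)C)(C(C)C)C(C)C)c2c(c1C/C=C(\C)CCC=C(C)C)O[C@H](c1ccccc1)CC2=O | intermediate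
10 | (2S)-8-geranyl-5-hydroxy-7-methoxy-2-phenylchroman-4-one | COc1cc(O)c2c(c1C/C=C(\C)CCC=C(C)C)O[C@H](c1ccccc1)CC2=O | target

**Step count and risks**

Total step count: 6. Longest linear sequence: 6 steps (from 1).

Steps most likely to fail:

Step 5. The carbene may be diverted into oxonium ylide formation at the benzyloxy oxygen followed by a 1,2-benzyl shift, or the catalyst may discriminate the two enantiotopic benzylic hydrogens poorly. The fallback gives up the insertion and builds C2 by asymmetric conjugate arylation. It sets out from 4: condensation with Me2NCH(OMe)2 in toluene at 90 °C would give the enaminone (E)-3-(dimethylamino)-1-[3-geranyl-2-hydroxy-4-methoxy-6-(triisopropylsilyloxy)phenyl]prop-2-en-1-one F1. Mild acid treatment (Me3SiCl, CH2Cl2, rt) should close this to 8-geranyl-7-methoxy-5-(triisopropylsilyloxy)-4H-chromen-4-one F2. Conjugate addition of PhB(OH)2 to F2 under Pd(OCOCF3)2 with the enantiomer of t-BuPyOx that delivers the (2S) product (NH4PF6, H2O, 1,2-dichloroethane, 60 °C) would then return to the route at 9.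

Step 1. O-alkylation and double alkylation may compete with the single C-alkylation, leaving little of the mono-C-geranyl product. The fallback replaces the phenoxide alkylation by halogenation and cross-coupling. It sets out from 1: mono-iodination with N-iodosuccinimide (1.0 equiv, MeCN, 0 °C) would give 3'-iodo-2',6'-dihydroxy-4'-methoxyacetophenone F3. Stille coupling of F3 with (E)-geranyltributylstannane (Pd2(dba)3, P(2-furyl)3, LiCl, DMF, 60 °C) would return to the route at 3.

Step 2. Silylation may occur at the more hindered hydroxyl or at both, so that the benzyl group would later be placed on the wrong oxygen. The fallback fixes the regiochemistry by symmetry instead of sterics and replaces steps 1 and 2. It sets out from 1: mono-silylation (TIPSCl, imidazole, CH2Cl2), unambiguous because the two hydroxyls are equivalent, would give 2'-hydroxy-4'-methoxy-6'-(triisopropylsilyloxy)acetophenone F4. Iodination ortho to the free hydroxyl with N-iodosuccinimide, the other open position being shielded by the silyl ether, would give 2'-hydroxy-3'-iodo-4'-methoxy-6'-(triisopropylsilyloxy)acetophenone F5. Stille coupling of F5 with (E)-geranyltributylstannane (Pd2(dba)3, P(2-furyl)3, LiCl, DMF, 60 °C) would return to the route at 4.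

**Further compounds**

F1 | step 5 | (E)-3-(dimethylamino)-1-[3-geranyl-2-hydroxy-4-methoxy-6-(triisopropylsilyloxy)phenyl]prop-2-en-1-one | CN(C)/C=C/C(=O)c1c(O[Si](C(C)C)(C(C)C)C(C)C)cc(OC)c(C/C=C(\C)CCC=C(C)C)c1O
F2 | step 5 | 8-geranyl-7-methoxy-5-(triisopropylsilyloxy)-4H-chromen-4-one | COc1cc(O[Si](C(C)C)(C(C)C)C(C)C)c2c(c1C/C=C(\C)CCC=C(C)C)OC=CC2=O
F3 | step 1 | 3'-iodo-2',6'-dihydroxy-4'-methoxyacetophenone | CC(=O)c1c(O)cc(OC)c(I)c1O
F4 | step 2 | 2'-hydroxy-4'-methoxy-6'-(triisopropylsilyloxy)acetophenone | CC(=O)c1c(O[Si](C(C)C)(C(C)C)C(C)C)cc(OC)cc1O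
F5 | step 2 | 2'-hydroxy-3'-iodo-4'-methoxy-6'-(triisopropylsilyloxy)acetophenone | CC(=O)c1c(O[Si](C(C)C)(C(C)C)C(C)C)cc(OC)c(I)c1O
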